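Arene carbon C5 of the resorcinol ring together with side chain C1′–C17′ is the intact C18 chain of ricinoleic acid (its carboxyl carbon becomes C5), so only ring carbons C1–C4 and C6 have to be added. A single Michael–Claisen annulation of dimethyl malonate onto a methyl enone makes ring bonds C5–C6 and C1–C2 and closes the six-membered carbocycle at the dihydroresorcylate level; aromatisation and decarboxylation finish. The annulation precursor is the C21 (3E,12Z,15S)-enone silyl ether, reached from methyl ricinoleate by inversion at C12, silylation, half-reduction and acetonyl Wittig extension; the inverted chain stereocentre and the Z-alkene come from the chiral pool.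

Key step: step 5

Remark: the arene is numbered C1 (OH), C2, C3 (OH), C4, C5 (chain), C6 and the chain C1′ (benzylic) to C17′; 10 and 11 are drawn as keto tautomers (they should exist largely as enols) and their ring sp3 centres, like C4 of 9, are left undefined because step 6 erases them.

Step 1

Reactants: 1 methyl ricinoleate, methyl (9Z,12R)-12-hydroxyoctadec-9-enoate

Product: 3 methyl (9Z,12S)-12-hydroxyoctadec-9-enoate, via 12S 4-nitrobenzoate diester 2 (not isolated)

Conditions: 4-O2NC6H4CO2H, PPh3, DIAD, THF, 0 °C → rt; then K2CO3, MeOH, rt

Reagents that add atoms: 4-nitrobenzoic acid, `O=C(O)c1ccc(cc1)[N+](=O)[O-]`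

Why: Mitsunobu esterification: the C12 hydroxyl is activated as its oxyphosphonium salt and displaced by 4-nitrobenzoate in an SN2 step that inverts C12 from R to S (the acid supplies the new C12 oxygen), after which K2CO3-mediated transesterification in MeOH frees the inverted alcohol while the C1 methyl ester is merely exchanged with the solvent.

Step 2

Reactants: 3 methyl (9Z,12S)-12-hydroxyoctadec-9-enoate

Product: 4 methyl (9Z,12S)-12-(tert-butyldimethylsilyloxy)octadec-9-enoate

Conditions: TBSCl, imidazole, DMF, rt

Reagents that add atoms: tert-butyldimethylsilyl chloride, `CC(C)(C)[Si](C)(C)Cl`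

Why: Imidazole-promoted O-silylation of an unhindered secondary alcohol, which bonds silicon to oxygen only and so leaves the 12S centre untouched while masking the hydroxyl for the hydride step.

Step 3

Reactants: 4 methyl (9Z,12S)-12-(tert-butyldimethylsilyloxy)octadec-9-enoate

Product: 5 (9Z,12S)-12-(tert-butyldimethylsilyloxy)octadec-9-enal

Conditions: i-Bu2AlH (1.1 equiv), CH2Cl2, −78 °C; MeOH quench, aq. potassium sodium tartrate

Reagents that add atoms: none

Why: Partial ester reduction with i-Bu2AlH: at −78 °C one hydride gives a tetrahedral aluminium hemiacetal that does not collapse until the quench, so the aldehyde is released only after the hydride is destroyed, and neither the silyl ether nor the Z-alkene reacts.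

Step 4

Reactants: 5 (9Z,12S)-12-(tert-butyldimethylsilyloxy)octadec-9-enal; 6 1-(triphenylphosphoranylidene)propan-2-one

Product: 7 (3E,12Z,15S)-15-(tert-butyldimethylsilyloxy)henicosa-3,12-dien-2-one

Conditions: toluene, 90 °C

Reagents that add atoms: none

Why: Wittig olefination with a ketone-stabilised ylide, which attacks only the aldehyde and gives the E-enone under the usual thermodynamic preference of stabilised ylides, under neutral conditions that leave the Z-alkene, silyl ether and 15S centre unchanged.

Step 5

Reactants: 7 (3E,12Z,15S)-15-(tert-butyldimethylsilyloxy)henicosa-3,12-dien-2-one; 8 dimethyl malonate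

Product: 10 methyl 6-[(8Z,11S)-11-(tert-butyldimethylsilyloxy)heptadec-8-en-1-yl]-2,4-dioxocyclohexane-1-carboxylate, via Michael adduct 9 (not isolated)

Conditions: NaOMe (1.3 equiv), MeOH, reflux; then cold 1 M HCl to pH 3–4

Reagents that add atoms: none

Why: NaOMe converts 8 into its enolate, which adds 1,4 to the E-enone of 7 at C4, the β-carbon that carries the chain, to give 9 (future arene bond C5–C6); proton exchange then provides the methyl-ketone enolate, whose terminal carbon attacks one malonate ester carbonyl and expels methoxide (future arene bond C1–C2), and deprotonation of the resulting cyclic β-diketone by methoxide pulls both equilibria forward. The closest known reaction type is the malonate Michael addition–Claisen (Dieckmann-type) condensation of alk-3-en-2-ones that gives the dihydroresorcylate precursors of 5-alkylresorcinols. The single ring is closed by a 6-exo-trig C-acylation; closure through the internal α-carbon C3 would need a four-membered ring and should not compete. The two new sp3 ring centres of 10 (C1 and C6) are not controlled and need not be, because 10 is an equilibrating keto–enol and diastereomer mixture that becomes planar in step 6, while the 15S silyl ether carbon and the Z-alkene are remote and inert to methoxide. The step therefore needs only regioselectivity, which is secured by the polarity of the enone (nucleophile to the β-carbon) together with the preference for the six-membered ring, fixing the 1,3-dioxygen and 5-alkyl pattern.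

Step 6

Reactants: 10 methyl 6-[(8Z,11S)-11-(tert-butyldimethylsilyloxy)heptadec-8-en-1-yl]-2,4-dioxocyclohexane-1-carboxylate

Product: 12 methyl 6-[(8Z,11S)-11-(tert-butyldimethylsilyloxy)heptadec-8-en-1-yl]-2,4-dihydroxybenzoate, via 3-bromo dione ester 11 (not isolated)

Conditions: CuBr2 (2.1 equiv), LiBr, MeCN, 0 °C → rt

Reagents that add atoms: none

Why: Bromination–dehydrobromination aromatisation: CuBr2 brominates the strongly enolised β-diketone at C3 much faster than an isolated alkene reacts, and the bromo dione 11 loses HBr by 1,4-elimination through its dienol and tautomerises to the hydrogen-bonded resorcylate, a path known for cyclohexenones and cyclohexane-1,3-diones with CuBr2–LiBr.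

Step 7

Reactants: 12 methyl 6-[(8Z,11S)-11-(tert-butyldimethylsilyloxy)heptadec-8-en-1-yl]-2,4-dihydroxybenzoate

Product: 15 5-[(8Z,11S)-11-hydroxyheptadec-8-en-1-yl]benzene-1,3-diol, via silylated resorcylic acid 13 (not isolated), via silylated resorcinol 14 (not isolated)

Conditions: NaOH, MeOH–H2O, reflux, under Ar; then aq. HCl to pH 1, 40 °C

Reagents that add atoms: none

Why: Three standard events in one pot, ester saponification, protodecarboxylation of the β-resorcylic acid (ipso-protonation of the electron-rich ring, whose keto tautomer is a β-keto acid) and acid-catalysed solvolysis of the secondary silyl ether, none of which breaks the C11′–O bond or moves the Z-alkene, so the 11′S centre set in step 1 should reach the target unchanged.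

Compound list

```
1 | methyl ricinoleate, methyl (9Z,12R)-12-hydroxyoctadec-9-enoate | CCCCCC[C@@H](O)C/C=C\CCCCCCCC(=O)OC | starting material
2 | methyl (9Z,12S)-12-(4-nitrobenzoyloxy)octadec-9-enoate | CCCCCC[C@H](OC(=O)c1ccc(cc1)[N+](=O)[O-])C/C=C\CCCCCCCC(=O)OC | intermediate
3 | methyl (9Z,12S)-12-hydroxyoctadec-9-enoate | CCCCCC[C@H](O)C/C=C\CCCCCCCC(=O)OC | intermediate
4 | methyl (9Z,12S)-12-(tert-butyldimethylsilyloxy)octadec-9-enoate | CCCCCC[C@H](O[Si](C)(C)C(C)(C)C)C/C=C\CCCCCCCC(=O)OC | intermediate
5 | (9Z,12S)-12-(tert-butyldimethylsilyloxy)octadec-9-enal | CCCCCC[C@H](O[Si](C)(C)C(C)(C)C)C/C=C\CCCCCCCC=O | intermediate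
6 | 1-(triphenylphosphoranylidene)propan-2-one | CC(=O)C=P(c1ccccc1)(c1ccccc1)c1ccccc1 | starting material
7 | (3E,12Z,15S)-15-(tert-butyldimethylsilyloxy)henicosa-3,12-dien-2-one | CCCCCC[C@H](O[Si](C)(C)C(C)(C)C)C/C=C\CCCCCCC/C=C/C(C)=O | intermediate
8 | dimethyl malonate | COC(=O)CC(=O)OC | starting material
9 | dimethyl 2-[(12Z,15S)-15-(tert-butyldimethylsilyloxy)-2-oxohenicos-12-en-4-yl]propanedioate | CCCCCC[C@H](O[Si](C)(C)C(C)(C)C)C/C=C\CCCCCCCC(CC(C)=O)C(C(=O)OC)C(=O)OC | intermediate
10 | methyl 6-[(8Z,11S)-11-(tert-butyldimethylsilyloxy)heptadec-8-en-1-yl]-2,4-dioxocyclohexane-1-carboxylate | CCCCCC[C@H](O[Si](C)(C)C(C)(C)C)C/C=C\CCCCCCCC1CC(=O)CC(=O)C1C(=O)OC | intermediate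
11 | methyl 3-bromo-6-[(8Z,11S)-11-(tert-butyldimethylsilyloxy)heptadec-8-en-1-yl]-2,4-dioxocyclohexane-1-carboxylate | CCCCCC[C@H](O[Si](C)(C)C(C)(C)C)C/C=C\CCCCCCCC1CC(=O)C(Br)C(=O)C1C(=O)OC | intermediate
12 | methyl 6-[(8Z,11S)-11-(tert-butyldimethylsilyloxy)heptadec-8-en-1-yl]-2,4-dihydroxybenzoate | CCCCCC[C@H](O[Si](C)(C)C(C)(C)C)C/C=C\CCCCCCCc1cc(O)cc(O)c1C(=O)OC | intermediate
13 | 6-[(8Z,11S)-11-(tert-butyldimethylsilyloxy)heptadec-8-en-1-yl]-2,4-dihydroxybenzoic acid | CCCCCC[C@H](O[Si](C)(C)C(C)(C)C)C/C=C\CCCCCCCc1cc(O)cc(O)c1C(=O)O | intermediate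
14 | 5-[(8Z,11S)-11-(tert-butyldimethylsilyloxy)heptadec-8-en-1-yl]benzene-1,3-diol | CCCCCC[C@H](O[Si](C)(C)C(C)(C)C)C/C=C\CCCCCCCc1cc(O)cc(O)c1 | intermediate
15 | 5-[(8Z,11S)-11-hydroxyheptadec-8-en-1-yl]benzene-1,3-diol | CCCCCC[C@H](O)C/C=C\CCCCCCCc1cc(O)cc(O)c1 | target
```

Total step count: 7. Longest linear sequence: 7 steps, from 1 to 15.

Steps most likely to fail

Step 6: electrophilic bromine may be diverted to the side-chain alkene, or a second bromination may occur on the newly formed electron-rich ring. The HBr released may also remove the silyl group early, which would be harmless because step 7 removes it anyway. Fallback: setting out from 10, the halogenation is replaced by a halogen-free dehydrogenation, hydride abstraction from the enol by DDQ in dioxane at 80 °C. This should give the resorcylate directly and rejoins the route at 12. No compound outside the list is formed (F0).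

Step 5: base-induced self-condensation or γ-deprotonation of the enone may outrun conjugate addition, or the sequence may stall at the open-chain adduct if Claisen closure is slow. Fallback: setting out from aldehyde 5, the same ring is built from the complementary pair of partners. Wittig reaction with methyl (triphenylphosphoranylidene)acetate should give methyl (2E,11Z,14S)-14-(tert-butyldimethylsilyloxy)icosa-2,11-dienoate F1. Methyl acetoacetate and NaOMe in refluxing MeOH should then add through the acetoacetate α-carbon to give dimethyl 2-acetyl-3-[(8Z,11S)-11-(tert-butyldimethylsilyloxy)heptadec-8-en-1-yl]pentanedioate F2. Claisen attack of its acetyl methyl group on the chain ester (ring bond C2–C3 instead of C1–C2) closes the same dione ester, so the route is rejoined at 10.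

Step 1: the activated homoallylic oxyphosphonium may eliminate to a conjugated diene, or inversion may be incomplete if an acyloxyphosphonium pathway intervenes. Fallback: setting out from 1, activation and displacement are separated. MsCl and Et3N in CH2Cl2 should give methyl (9Z,12R)-12-(methanesulfonyloxy)octadec-9-enoate F3. CsOAc with 18-crown-6 in toluene should displace the sulfonate by SN2 with inversion to give methyl (9Z,12S)-12-acetoxyoctadec-9-enoate F4. K2CO3 in MeOH then removes the acetate and the route is rejoined at 3.

Further compounds

```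
F0 | step 6 | none | none
F1 | step 5 | methyl (2E,11Z,14S)-14-(tert-butyldimethylsilyloxy)icosa-2,11-dienoate | CCCCCC[C@H](O[Si](C)(C)C(C)(C)C)C/C=C\CCCCCCC/C=C/C(=O)OC
F2 | step 5 | dimethyl 2-acetyl-3-[(8Z,11S)-11-(tert-butyldimethylsilyloxy)heptadec-8-en-1-yl]pentanedioate | CCCCCC[C@H](O[Si](C)(C)C(C)(C)C)C/C=C\CCCCCCCC(CC(=O)OC)C(C(C)=O)C(=O)OC
F3 | step 1 | methyl (9Z,12R)-12-(methanesulfonyloxy)octadec-9-enoate | CCCCCC[C@@H](OS(C)(=O)=O)C/C=C\CCCCCCCC(=O)OC
F4 | step 1 | methyl (9Z,12S)-12-acetoxyoctadec-9-enoate | CCCCCC[C@H](OC(C)=O)C/C=C\CCCCCCCC(=O)OC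
```
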